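The earlier runs and the new flask are simulated on assumed constants, noise included.

At early times in this flask the solid first end groups fall 17 percentage points in 8.00 h while links rise 16 points, so the dissolved first end groups not yet linked stay a small pool: 5.50 % at 12.0 h and 7.90 % at 30.0 h.

the same everywhere: solid first end groups 20 mM

| flask | second end groups | remark | time |
|---|---|---|---|
| eta | 1 equiv | the very flask that is asked about, followed so far |  |
| flask | 1.00 equiv |  | 8.0 d |

eta run (percent of the solid first end groups charged)

| time / h | links / % | solid first end groups / % |
|---|---|---|
| 12.0 | 25.5 | 69.0 |
| 20.0 | 41.3 | 52.3 |
| 30.0 | 59.7 | 32.4 |
| 60.0 | 76.3 | 1.1 |
| 96.0 | 76.7 | 0.7 |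
| 144 | 77.2 | 0 |

(each reading ± 1 percentage point)

- removed links is counted in
- at the start none of the solid first end groups is in solution
- additions bring no volume worth counting

- autumn: at 8.0 d add second end groups, 100 % of the amount charged, then wait 8.0 d
- spring: at 8.0 d take out 90 % of the links then present, then wait 8.0 d
- dusk: change nothing and wait 8.0 d more

- links, in percent of the solid first end groups first charged, at 8.0 d
- what to do for the largest gain in links; "none" if nothing gains more than 2 percentage points (autumn / spring / dusk / none)
- links present, with what was taken out counted in, in percent of the solid first end groups first charged, after autumn
- links present, with what was taken out counted in, in percent of the solid first end groups first charged, after spring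

By 60.0 h the solid reads 1.1 % and links stop climbing. I follow one second end group: it ends as a link or it doesn't. Its chance of ending as a link, read as the mean of the last three link readings at one equivalent, is 76.7 %; I call this the capture. So I commit to that figure for links at 8.0 d, and dusk gains nothing.

The weak link is what the stall means: a balance with second end groups still free, or second end groups gone. If it is a balance, free second end groups at 30.0 h are whatever links haven't taken, and links over the product of the free amounts, as fractions of the charge, reads 18.8. On the plateau it reads 14.2, which is lower, yet links still rise afterwards to 76.3 %. With a scatter of 1 point this is a lean, not a proof, but I take the stall as spent second end groups. Then spring returns none of them, and the total stays at the capture. In autumn the fresh charge meets the first end groups not yet linked, so the capture, read while solid was still going into solution, does not carry over: the gain is bounded by the 23.3 % unlinked, against a margin of 2 points, and autumn is my choice.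

The forecast says 77 %, autumn, 94 % after autumn and 88.5 % after spring, on the ground that “This looks like a true reversible equilibrium”. On spring it parts from my reckoning.

The flask gives 76.7 %, autumn with 94.2 %, and 76.7 % after spring, a gain of 0 points.

    first end groups + second end groups → links (k = 31.0 M⁻¹ h⁻¹)
    first end groups + second end groups → rings, rate k2*[first end groups] as long as [second end groups] is above zero (k = 0.00910 h⁻¹)
    second end groups → decomposed reagent (k = 0.00860 h⁻¹)
    solid first end groups ⇌ first end groups, rate k4*(cs4 - [first end groups]) while solid is left; crystals form when [first end groups] > cs4 (solubility = 4.00 mM, k = 0.160 h⁻¹)

The second end groups, the limiting reagent here, stand at 0 % at 192 h. Spring's total equals the capture, 76.7 %. In the neighbour charged with 8.0 mM of solid at the same equivalents, the capture gives 76.7 % again; that flask gives 75.8 %, with 0 % of its second end groups left.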